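**Assumptions and conventions.** Commercial (±)-naringenin is used as the racemate. The C3–C6'' axis of the target is taken as freely rotating, so C2'' is the only stereochemical element to control. The relative configuration at C2/C3 of the chromanone half in 11–17 is left unassigned, because both carbons become sp2 in step 8. Locants: flavone unit unprimed (benzo ring A, pyranone ring C, 4-hydroxyphenyl ring B); flavan unit double-primed (benzo ring D, dihydropyran ring F, 4-hydroxyphenyl ring E).

Route in one sentence: a [2,3]-sigmatropic rearrangement of an aryloxysulfonium ylide, assembled on sulfur from a 3-(methylsulfanyl)flavanone and the 5-hydroxyl of a (2S)-flavan, forms the C3–C6'' bond.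

## Structural features

The target is a C–C linked biflavonoid: an apigenin unit (rings A, C, B) is joined through C3 of ring C to C6'' of a (2S)-5,7,4'-trihydroxyflavan unit (rings D, F, E). The inter-unit bond C3–C6'' is the crux. C3 is a fully substituted vinylogous-ester carbon flanked by C4=O and the C2 aryl group, and C6'' is flanked by the 5''- and 7''-oxygens, so the bond is of the tetra-ortho-substituted biaryl type. Ring D is a phloroglucinol ring with two nucleophilic CH positions, and in 5,7-dioxygenated flavans electrophiles normally prefer C8'', whereas the target is substituted at C6''. There is a single stereocentre, C2'' (S), with no neighbouring stereocentre; it is a benzylic ether carbon bearing a para-oxygenated aryl group and can ionise (racemisation or ring opening) under strong Brønsted or Lewis acid. Six phenols make the free compound oxidation-sensitive and call for protection that is removable under neutral conditions; methyl ethers, which need BBr3, are excluded by the lability of C2''. The real difficulty is to make the hindered C3–C6'' bond at C6'' and not at C8'' while leaving C2'' untouched. The key step exploits two features: the O5''–C5''–C6'' phenol unit of ring D, in which C6'' is the only free ortho carbon of O5'' because the other one, C4a'', is the ring fusion; and the fact that ring C can be carried as a chroman-4-one whose C3 is an enolisable sp3 carbon able to bear sulfur.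

## Logic of the disconnections

**20 ⇒ 19.** Five O–CH2Ph bonds are cut. Benzyl ethers are chosen because hydrogenolysis is neutral and spares the acid-labile C2''–O1'' bond; the 5''-OH is already free. The demand on the forward step is that the tetrasubstituted C2=C3 bond and the cyclic benzylic ether survive, and that no sulfur is left to poison the catalyst.

**19 ⇒ 16.** The C2=C3 π bond is traced back to a C3–S bond and a C2–H bond. This takes ring C to the chromanone level, where C3 is sp3. Sulfur is thus both the handle of the key step and the leaving group that returns the unsaturation. The demand is an elimination that works whatever the relative configuration at C2/C3; the free 5''-OH ortho to the C3 aryl group offers a path through an ortho-quinone methide that has no geometric requirement.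

**16 ⇒ 11 + 5 (key disconnection).** The C3–C6'' bond is cut. In the forward sense it is made by a [2,3]-shift within an S–O5'' tether, so the bond forms intramolecularly, to an sp3 carbon, and only at the ortho carbon of O5''. The gain is large: the dimer falls into two monomeric C15 flavonoid derivatives of equal size. The demand is that the S–O bond forms at the one free hydroxyl of 5, and that the ylide rearranges faster than it fragments.

**11 ⇒ 9.** The C3–S bond is cut (enolate sulfenylation). The demand is that the enolate of 9 is trapped before it ring-opens to a chalcone.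

**9 ⇒ 8 ⇒ 6 + 7.** The O1–C2 bond (oxa-Michael closure) and the Cα=Cβ bond (aldol condensation) are cut, the standard flavanone assembly. A racemate suffices, since C2 of this half ends up sp2.

**5 ⇒ 3 ⇒ 2.** The C4''–H bond is traced to C4''–OH and then to C4''=O. The C2'' stereocentre is secured at the ketone stage by a catalyst-controlled kinetic resolution of a racemic flavanone. The demand is that deoxygenation at C4'' does not ionise C2''.

**2 ⇒ 1.** Two O–benzyl bonds are cut. Chelation of the 5-OH to C4=O leaves exactly one hydroxyl unprotected, and this hydroxyl later becomes the sulfonium tether of the key step. No separate differentiation of the 5- and 7-oxygens is needed.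

## Other disconnections considered

**Alternative 1:** Cut C3–C6'' as a biaryl cross-coupling, the first plan that comes to mind. The forward key step would be a Suzuki–Miyaura coupling of the 3-iodoflavone A1 with the flavan-6-ylboronic acid A2. Three structural grounds speak against it. A fully protected 5,7-dioxygenated flavan is functionalised at C8'' in preference to C6'', so A2 has no direct regioselective access. A 2,6-dialkoxyarylboron reagent is prone to protodeboronation. The coupling must create a tetra-ortho-substituted axis next to a carbonyl. The chosen plan forms the same bond through a five-membered cyclic transition state, with the position dictated by the tether.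

**Alternative 2:** Cut C3–C6'' by the nitrogen analogue of the chosen step. The forward key step would be a [3,3]-sigmatropic shift of the ene-hydroxylamine tautomer of the O-aryl oxime ether A3, made from 9 and the O-arylhydroxylamine of 5. The regiocontrol would be the same. However, after the shift C3 still carries a hydrogen and C4 is an imine, so the liberated 5''-OH is expected to close on C4 and lose ammonia, giving the aromatic benzofuran A4 as a thermodynamic sink. The sulfur ylide gives a quaternary C3 that cannot aromatise in this way, and it carries its own leaving group for the later unsaturation. Making the O-arylhydroxylamine would also add steps.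

**Alternative 3:** Build ring F last by cutting O1''–C2'' and C3''–C4''. The forward key step would be an acid-catalysed ortho-quinone methide hetero-Diels–Alder reaction of the hydroxybenzyl alcohol A5 with the styrene A6 under a chiral phosphoric acid. The symmetry of the 2,6-dioxygenated aryl group would settle the C6''/C8'' question. The hindered C3–aryl bond would still have to come from a cross-coupling of a 2,6-dialkoxyaryl metal. A5 needs differentiated protection and an extra hydroxymethylation. The only stereocentre would be set at the last C–C bond-forming event, under acid, with a styrene that has no hydrogen-bonding handle for the catalyst. Resolving a simple flavanone early is more secure and shorter.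

Key step: step 7

## Route

Step 1
Reactants: 1 (±)-naringenin
Product: 2 rac-7-(benzyloxy)-2-[4-(benzyloxy)phenyl]-5-hydroxychroman-4-one
Conditions: BnBr (2.1 equiv), K2CO3, DMF, rt
Reagents that add atoms: benzyl bromide, BrCc1ccccc1
Why: Williamson etherification; the 5-OH is held in a hydrogen bond to C4=O and is much less nucleophilic, so only the 7- and 4'-hydroxyls react. Base-induced chalcone equilibration is harmless on a racemate.

Step 2
Reactants: 2 rac-7-(benzyloxy)-2-[4-(benzyloxy)phenyl]-5-hydroxychroman-4-one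
Product: 3 (2S,4S)-7-(benzyloxy)-2-[4-(benzyloxy)phenyl]chromane-4,5-diol
Conditions: RuCl(p-cymene)[(S,S)-TsDPEN] (1 mol %), HCO2H/Et3N (5:2), EtOAc, 30 °C, stopped near half conversion; chromatography on Et3N-deactivated silica
Reagents that add atoms: none
Why: Noyori–Ikariya asymmetric transfer hydrogenation run as a kinetic resolution. The (S,S)-catalyst should deliver hydride to give the 4S carbinol, as it does with chroman-4-one, and this is matched only for the (2S)-ketone, which gives the 2,4-cis diol; C2 is thus selected, not created. The unreacted (2R)-enantiomer of 2 is separated and can be racemised with base through the chalcone and recycled.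

Step 3
Reactants: 3 (2S,4S)-7-(benzyloxy)-2-[4-(benzyloxy)phenyl]chromane-4,5-diol
Product: 5 (2S)-7-(benzyloxy)-2-[4-(benzyloxy)phenyl]chroman-5-ol, via ortho-quinone methide 4 (not isolated)
Conditions: Et3SiH (3 equiv), TFA (2 equiv), CH2Cl2, −78 → −30 °C; cold NaHCO3 quench
Reagents that add atoms: none
Why: Ionic hydrogenation; the C4 carbinol is ortho to the 5-OH and ortho/para to two further oxygens, so it ionises at low temperature to 4 (or its conjugate acid), and hydride adds at C4 to restore the phenol. C2 is remote, and the mono-activated C2–O1 ether should not ionise under these cold, acid-limited conditions.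

Step 4
Reactants: 6 1-[2,4-bis(benzyloxy)-6-hydroxyphenyl]ethan-1-one; 7 4-(benzyloxy)benzaldehyde
Product: 8 (E)-1-[2,4-bis(benzyloxy)-6-hydroxyphenyl]-3-[4-(benzyloxy)phenyl]prop-2-en-1-one
Conditions: KOH (aq.), EtOH/THF, rt
Reagents that add atoms: none
Why: Claisen–Schmidt condensation of a methyl ketone with a non-enolisable aldehyde; dehydration gives the conjugated E-chalcone.

Step 5
Reactants: 8 (E)-1-[2,4-bis(benzyloxy)-6-hydroxyphenyl]-3-[4-(benzyloxy)phenyl]prop-2-en-1-one
Product: 9 rac-5,7-bis(benzyloxy)-2-[4-(benzyloxy)phenyl]chroman-4-one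
Conditions: NaOAc, EtOH, reflux
Reagents that add atoms: none
Why: Intramolecular oxa-Michael addition (6-endo-trig) of the 2'-phenol, favoured for 6'-alkoxychalcones; the racemate is sufficient because C2 becomes sp2 in step 8.

Step 6
Reactants: 9 rac-5,7-bis(benzyloxy)-2-[4-(benzyloxy)phenyl]chroman-4-one
Product: 11 rac-5,7-bis(benzyloxy)-2-[4-(benzyloxy)phenyl]-3-(methylsulfanyl)chroman-4-one, via lithium enolate 10 (not isolated)
Conditions: LiN(SiMe3)2 (1.1 equiv), THF, −78 °C; cannulated into MeSSO2Me (1.2 equiv), −78 °C; AcOH quench at −78 °C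
Reagents that add atoms: S-methyl methanethiosulfonate, CSS(C)(=O)=O
Why: α-Sulfenylation of a kinetic lithium enolate with a thiosulfonate; −78 °C suppresses E1cB ring opening, and inverse addition limits double sulfenylation. The 2,3-trans isomer should predominate, but the configuration is irrelevant.

Step 7
Reactants: 11 rac-5,7-bis(benzyloxy)-2-[4-(benzyloxy)phenyl]-3-(methylsulfanyl)chroman-4-one; 5 (2S)-7-(benzyloxy)-2-[4-(benzyloxy)phenyl]chroman-5-ol
Product: 16 5,7-bis(benzyloxy)-2-[4-(benzyloxy)phenyl]-3-{(2S)-7-(benzyloxy)-2-[4-(benzyloxy)phenyl]-5-hydroxychroman-6-yl}-3-(methylsulfanyl)chroman-4-one, via chlorosulfonium chloride 12 (not isolated), via aryloxysulfonium chloride 13 (not isolated), via sulfonium ylide 14 (not isolated), via cyclohexadienone 15 (not isolated)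
Conditions: SO2Cl2 (1.0 equiv), CH2Cl2, −78 °C; 5 (1.0 equiv), −78 → −50 °C; Et3N (3 equiv), −78 °C → rt
Reagents that add atoms: none
Why: This is a Gassman-type ortho-alkylation of a phenol with a β-keto sulfide, the oxygen counterpart of the Sommelet–Hauser rearrangement. Sulfur of 11 is chlorinated to 12, the only free hydroxyl of 5 displaces chloride at sulfur to give 13, and Et3N removes the C3–H, which is acidified by both C4=O and the sulfonium centre, to give the stabilised ylide 14. The ylide undergoes a concerted [2,3]-sigmatropic shift through a five-membered envelope transition state (C3, S, O5'', C5'', C6''): the S–O bond breaks as the C3–C6'' bond forms, and the resulting dienone 15 is tautomerised by Et3N to the phenol 16, which makes the step irreversible. No ring is closed; the step makes the most hindered bond of the target as an intramolecular bond to an sp3 carbon and not as a tetra-ortho-substituted biaryl coupling. The regioselectivity the target needs (C6'' and not C8'') is secured by the tether: from O5'' the ylide carbon can reach only C6'' or the blocked ring-fusion carbon C4a'', attack at C4a'' would give a dienone that cannot tautomerise, and C8'' is para to O5'' and out of reach. A dissociative Pummerer pathway, which would lose this control, is disfavoured because the acylthionium ion it requires is destabilised by the adjacent C4 carbonyl. The new quaternary centre at C3 should form by approach of the arene anti to the C2 aryl group, but this has no consequence because C2 and C3 both become sp2 in step 8, and the (2S) centre of the flavan is a spectator that sees only cold, briefly acidic and then basic conditions. Because C3 of 16 carries no hydrogen, the liberated 5''-OH can add reversibly to C4=O but cannot dehydrate to a benzofuran, the usual fate of phenol/β-keto sulfide adducts.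

Step 8
Reactants: 16 5,7-bis(benzyloxy)-2-[4-(benzyloxy)phenyl]-3-{(2S)-7-(benzyloxy)-2-[4-(benzyloxy)phenyl]-5-hydroxychroman-6-yl}-3-(methylsulfanyl)chroman-4-one
Product: 19 5,7-bis(benzyloxy)-2-[4-(benzyloxy)phenyl]-3-{(2S)-7-(benzyloxy)-2-[4-(benzyloxy)phenyl]-5-hydroxychroman-6-yl}-4H-chromen-4-one, via sulfoxide 17 (not isolated), via ortho-quinone methide 18 (not isolated)
Conditions: mCPBA (1.0 equiv), CH2Cl2, −78 °C; then DBU (3 equiv), toluene, 80 °C
Reagents that add atoms: none
Why: Sulfur is oxidised far faster than the arenes at −78 °C; with base the 5''-phenoxide expels methanesulfenate from the doubly activated benzylic C3 to give 18, whose C2–H shifts to oxygen (1,5-hydrogen shift or base-mediated tautomerisation) to give the aromatic flavone. A sulfoxide diastereomer with a syn C2–H can also undergo thermal sulfoxide syn-elimination to the same product, so the outcome does not depend on configuration; the quaternary C3 excludes enolate ring opening.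

Step 9
Reactants: 19 5,7-bis(benzyloxy)-2-[4-(benzyloxy)phenyl]-3-{(2S)-7-(benzyloxy)-2-[4-(benzyloxy)phenyl]-5-hydroxychroman-6-yl}-4H-chromen-4-one
Product: 20 5,7-dihydroxy-3-[(2S)-5,7-dihydroxy-2-(4-hydroxyphenyl)chroman-6-yl]-2-(4-hydroxyphenyl)-4H-chromen-4-one
Conditions: H2 (1 atm), Pd(OH)2/C, THF/MeOH, rt
Reagents that add atoms: none
Why: Hydrogenolysis of five aryl benzyl ethers under neutral conditions; the tetrasubstituted, conjugated C2=C3 bond and the cyclic C2''–O1'' ether should survive at 1 atm, and the absence of acid keeps C2'' configurationally intact.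

## Compound list

1 | (±)-naringenin, rac-5,7-dihydroxy-2-(4-hydroxyphenyl)chroman-4-one | O=C1CC(c2ccc(O)cc2)Oc2cc(O)cc(O)c12 | starting material
2 | rac-7-(benzyloxy)-2-[4-(benzyloxy)phenyl]-5-hydroxychroman-4-one | O=C1CC(c2ccc(OCc3ccccc3)cc2)Oc2cc(OCc3ccccc3)cc(O)c12 | intermediate
3 | (2S,4S)-7-(benzyloxy)-2-[4-(benzyloxy)phenyl]chromane-4,5-diol (2,4-cis) | O[C@H]1C[C@@H](c2ccc(OCc3ccccc3)cc2)Oc2cc(OCc3ccccc3)cc(O)c12 | intermediate
4 | ortho-quinone methide, (2S)-7-(benzyloxy)-2-[4-(benzyloxy)phenyl]-2,3-dihydro-5H-chromen-5-one (C4=C4a, C6=C7, C8=C8a) | O=C1C=C(OCc2ccccc2)C=C2O[C@H](c3ccc(OCc4ccccc4)cc3)CC=C12 | intermediate (not isolated)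
5 | (2S)-7-(benzyloxy)-2-[4-(benzyloxy)phenyl]chroman-5-ol | Oc1cc(OCc2ccccc2)cc2c1CC[C@@H](c1ccc(OCc3ccccc3)cc1)O2 | intermediate
6 | 1-[2,4-bis(benzyloxy)-6-hydroxyphenyl]ethan-1-one | CC(=O)c1c(O)cc(OCc2ccccc2)cc1OCc1ccccc1 | starting material
7 | 4-(benzyloxy)benzaldehyde | O=Cc1ccc(OCc2ccccc2)cc1 | starting material
8 | (E)-1-[2,4-bis(benzyloxy)-6-hydroxyphenyl]-3-[4-(benzyloxy)phenyl]prop-2-en-1-one | O=C(/C=C/c1ccc(OCc2ccccc2)cc1)c1c(O)cc(OCc2ccccc2)cc1OCc1ccccc1 | intermediate
9 | rac-5,7-bis(benzyloxy)-2-[4-(benzyloxy)phenyl]chroman-4-one | O=C1CC(c2ccc(OCc3ccccc3)cc2)Oc2cc(OCc3ccccc3)cc(OCc3ccccc3)c12 | intermediate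
10 | lithium 5,7-bis(benzyloxy)-2-[4-(benzyloxy)phenyl]-2H-chromen-4-olate (enolate of 9) | [Li+].[O-]C1=CC(c2ccc(OCc3ccccc3)cc2)Oc2cc(OCc3ccccc3)cc(OCc3ccccc3)c12 | intermediate (not isolated)
11 | rac-5,7-bis(benzyloxy)-2-[4-(benzyloxy)phenyl]-3-(methylsulfanyl)chroman-4-one (C2/C3 unassigned) | CSC1C(c2ccc(OCc3ccccc3)cc2)Oc2cc(OCc3ccccc3)cc(OCc3ccccc3)c2C1=O | intermediate
12 | chloro(methyl){5,7-bis(benzyloxy)-2-[4-(benzyloxy)phenyl]-4-oxochroman-3-yl}sulfonium chloride | C[S+](Cl)C1C(c2ccc(OCc3ccccc3)cc2)Oc2cc(OCc3ccccc3)cc(OCc3ccccc3)c2C1=O.[Cl-] | intermediate (not isolated)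
13 | ({(2S)-7-(benzyloxy)-2-[4-(benzyloxy)phenyl]chroman-5-yl}oxy)(methyl){5,7-bis(benzyloxy)-2-[4-(benzyloxy)phenyl]-4-oxochroman-3-yl}sulfonium chloride | C[S+](Oc1cc(OCc2ccccc2)cc2c1CC[C@@H](c1ccc(OCc3ccccc3)cc1)O2)C1C(c2ccc(OCc3ccccc3)cc2)Oc2cc(OCc3ccccc3)cc(OCc3ccccc3)c2C1=O.[Cl-] | intermediate (not isolated)
14 | sulfonium ylide of 13 (carbanion at C3 of the chromanone) | C[S+](Oc1cc(OCc2ccccc2)cc2c1CC[C@@H](c1ccc(OCc3ccccc3)cc1)O2)[C-]1C(c2ccc(OCc3ccccc3)cc2)Oc2cc(OCc3ccccc3)cc(OCc3ccccc3)c2C1=O | intermediate (not isolated)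
15 | cyclohexa-2,4-dienone tautomer of 16 (C5''=O, sp3 C6''–H bearing the chromanone C3) | CSC1(C2C(OCc3ccccc3)=CC3=C(CC[C@@H](c4ccc(OCc5ccccc5)cc4)O3)C2=O)C(c2ccc(OCc3ccccc3)cc2)Oc2cc(OCc3ccccc3)cc(OCc3ccccc3)c2C1=O | intermediate (not isolated)
16 | 5,7-bis(benzyloxy)-2-[4-(benzyloxy)phenyl]-3-{(2S)-7-(benzyloxy)-2-[4-(benzyloxy)phenyl]-5-hydroxychroman-6-yl}-3-(methylsulfanyl)chroman-4-one (C2/C3 of the chromanone unassigned) | CSC1(c2c(OCc3ccccc3)cc3c(c2O)CC[C@@H](c2ccc(OCc4ccccc4)cc2)O3)C(c2ccc(OCc3ccccc3)cc2)Oc2cc(OCc3ccccc3)cc(OCc3ccccc3)c2C1=O | intermediate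
17 | S-oxide of 16, 3-(methanesulfinyl) analogue | CS(=O)C1(c2c(OCc3ccccc3)cc3c(c2O)CC[C@@H](c2ccc(OCc4ccccc4)cc2)O3)C(c2ccc(OCc3ccccc3)cc2)Oc2cc(OCc3ccccc3)cc(OCc3ccccc3)c2C1=O | intermediate (not isolated)
18 | ortho-quinone methide: C3 of the chromanone doubly bonded to C6'', C5''=O | O=C1C(=C2C(c3ccc(OCc4ccccc4)cc3)Oc3cc(OCc4ccccc4)cc(OCc4ccccc4)c3C2=O)C(OCc2ccccc2)=CC2=C1CC[C@@H](c1ccc(OCc3ccccc3)cc1)O2 | intermediate (not isolated)
19 | 5,7-bis(benzyloxy)-2-[4-(benzyloxy)phenyl]-3-{(2S)-7-(benzyloxy)-2-[4-(benzyloxy)phenyl]-5-hydroxychroman-6-yl}-4H-chromen-4-one | O=c1c(-c2c(OCc3ccccc3)cc3c(c2O)CC[C@@H](c2ccc(OCc4ccccc4)cc2)O3)c(-c2ccc(OCc3ccccc3)cc2)oc2cc(OCc3ccccc3)cc(OCc3ccccc3)c12 | intermediate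
20 | 5,7-dihydroxy-3-[(2S)-5,7-dihydroxy-2-(4-hydroxyphenyl)chroman-6-yl]-2-(4-hydroxyphenyl)-4H-chromen-4-one | O=c1c(-c2c(O)cc3c(c2O)CC[C@@H](c2ccc(O)cc2)O3)c(-c2ccc(O)cc2)oc2cc(O)cc(O)c12 | target

## Step count and least certain steps

Total: 9 steps. Longest linear sequence: 6 steps (1 → 2 → 3 → 7 → 8 → 9, or 4 → 5 → 6 → 7 → 8 → 9).

**Step 7 (key step).** Three processes are most likely to go wrong. The chlorosulfonium salt may collapse by a Pummerer-type α-chlorination at C3 before the hindered phenol has bonded to sulfur. The ylide may lose aryloxide to an acylthionium/phenoxide pair, which would recombine intermolecularly without the O5''→C6'' delivery. The electron-rich ring D may be chlorinated by positive chlorine. Steric retardation of the shift, which builds a quaternary carbon next to a di-ortho-substituted arene carbon, would favour all three.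
Fallback (sets out from 5 and 9, returns at 20): ortho-selective bromination of 5 (NBS, catalytic i-Pr2NH, CH2Cl2, 0 °C), directed by the free 5-OH, should give (2S)-7-(benzyloxy)-2-[4-(benzyloxy)phenyl]-6-bromochroman-5-ol F1. Benzylation (BnBr, K2CO3, DMF) gives (2S)-5,7-bis(benzyloxy)-2-[4-(benzyloxy)phenyl]-6-bromochromane F2. Bromine–lithium exchange (n-BuLi, THF, −78 °C) and quenching with 2-isopropoxy-4,4,5,5-tetramethyl-1,3,2-dioxaborolane gives the pinacol boronate F3. In parallel, 9 is dehydrogenated (catalytic I2, DMSO, 120 °C) to 5,7-bis(benzyloxy)-2-[4-(benzyloxy)phenyl]-4H-chromen-4-one F4, which is lithiated at C3 (LiN(i-Pr)2, THF, −78 °C) and iodinated with I2 to the 3-iodoflavone F5 (the same structure as A1). Suzuki–Miyaura coupling of F3 with F5 (Pd(OAc)2, SPhos, K3PO4, toluene/H2O, 100 °C) would give the hexa-O-benzyl ether F6, and hydrogenolysis as in step 9 gives 20.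

**Step 8.** The sulfoxide diastereomer that lacks a syn C2–H cannot undergo thermal syn-elimination, and its base-induced loss of sulfenate through 18 may be slow; Pummerer rearrangement at the S-methyl group or over-oxidation could then take over.
Fallback (from 16, returns at 19): S-methylation of 16 with MeOTf (CH2Cl2, 0 °C) gives the dimethylsulfonium triflate F7. Aqueous NaHCO3 then triggers loss of dimethyl sulfide, by anti-elimination or through 18, to give 19 without any oxidation.

**Step 2.** The hydrogen-bonded ketone may be reduced sluggishly, or the catalyst may discriminate poorly between the enantiomers, which would lower the enantiomeric purity carried into 5.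
Fallback (from 2, returns at 5): NaBH4 (MeOH/THF, 0 °C) reduces racemic 2 to the racemic 2,4-cis-chromane-4,5-diol F8. Ionic hydrogenation as in step 3 gives the racemic flavan-5-ol F9. Preparative chromatography on a chiral stationary phase then delivers 5, a classical resolution in place of the catalytic one.

**Step 6.** The lithium enolate may open by E1cB loss of the ring phenoxide to a chalcone, and the more acidic product may be sulfenylated a second time.
Fallback (from 9, returns at 11): soft enolisation (Me3SiOTf, Et3N, CH2Cl2, 0 °C) gives the trimethylsilyl enol ether F10. Sulfenylation with dimethyl(methylthio)sulfonium tetrafluoroborate (CH2Cl2, −40 °C) then gives 11 without a metal enolate.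

**Step 3.** Acid may ionise the C2–O1 ether as well, leading to epimerisation or over-reduction to a 1,3-diarylpropane, and the quinone methide may dimerise if hydride transfer is slow.
Fallback (from 3, returns at 5): acetylation (Ac2O, pyridine) gives the (2S,4S)-4,5-diacetate F11. NaBH4 in THF/EtOH cleaves the aryl acetate, the phenoxide expels the benzylic acetate to give 4 under basic conditions, and hydride adds at C4 to give 5.

## Further compounds

F1 | step 7 | (2S)-7-(benzyloxy)-2-[4-(benzyloxy)phenyl]-6-bromochroman-5-ol | Oc1c(Br)c(OCc2ccccc2)cc2c1CC[C@@H](c1ccc(OCc3ccccc3)cc1)O2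
F2 | step 7 | (2S)-5,7-bis(benzyloxy)-2-[4-(benzyloxy)phenyl]-6-bromochromane | Brc1c(OCc2ccccc2)cc2c(c1OCc1ccccc1)CC[C@@H](c1ccc(OCc3ccccc3)cc1)O2
F3 | step 7 | 2-{(2S)-5,7-bis(benzyloxy)-2-[4-(benzyloxy)phenyl]chroman-6-yl}-4,4,5,5-tetramethyl-1,3,2-dioxaborolane | CC1(C)OB(c2c(OCc3ccccc3)cc3c(c2OCc2ccccc2)CC[C@@H](c2ccc(OCc4ccccc4)cc2)O3)OC1(C)C
F4 | step 7 | 5,7-bis(benzyloxy)-2-[4-(benzyloxy)phenyl]-4H-chromen-4-one | O=c1cc(-c2ccc(OCc3ccccc3)cc2)oc2cc(OCc3ccccc3)cc(OCc3ccccc3)c12
F5 | step 7 | 5,7-bis(benzyloxy)-2-[4-(benzyloxy)phenyl]-3-iodo-4H-chromen-4-one | O=c1c(I)c(-c2ccc(OCc3ccccc3)cc2)oc2cc(OCc3ccccc3)cc(OCc3ccccc3)c12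
F6 | step 7 | 5,7-bis(benzyloxy)-2-[4-(benzyloxy)phenyl]-3-{(2S)-5,7-bis(benzyloxy)-2-[4-(benzyloxy)phenyl]chroman-6-yl}-4H-chromen-4-one | O=c1c(-c2c(OCc3ccccc3)cc3c(c2OCc2ccccc2)CC[C@@H](c2ccc(OCc4ccccc4)cc2)O3)c(-c2ccc(OCc3ccccc3)cc2)oc2cc(OCc3ccccc3)cc(OCc3ccccc3)c12
F7 | step 8 | dimethyl{5,7-bis(benzyloxy)-2-[4-(benzyloxy)phenyl]-3-[(2S)-7-(benzyloxy)-2-[4-(benzyloxy)phenyl]-5-hydroxychroman-6-yl]-4-oxochroman-3-yl}sulfonium trifluoromethanesulfonate | C[S+](C)C1(c2c(OCc3ccccc3)cc3c(c2O)CC[C@@H](c2ccc(OCc4ccccc4)cc2)O3)C(c2ccc(OCc3ccccc3)cc2)Oc2cc(OCc3ccccc3)cc(OCc3ccccc3)c2C1=O.[O-]S(=O)(=O)C(F)(F)F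
F8 | step 2 | rac-cis-7-(benzyloxy)-2-[4-(benzyloxy)phenyl]chromane-4,5-diol (racemate, 2,4-cis) | OC1CC(c2ccc(OCc3ccccc3)cc2)Oc2cc(OCc3ccccc3)cc(O)c12
F9 | step 2 | rac-7-(benzyloxy)-2-[4-(benzyloxy)phenyl]chroman-5-ol | Oc1cc(OCc2ccccc2)cc2c1CCC(c1ccc(OCc3ccccc3)cc1)O2
F10 | step 6 | {5,7-bis(benzyloxy)-2-[4-(benzyloxy)phenyl]-2H-chromen-4-yl}oxy(trimethyl)silane | C[Si](C)(C)OC1=CC(c2ccc(OCc3ccccc3)cc2)Oc2cc(OCc3ccccc3)cc(OCc3ccccc3)c12
F11 | step 3 | (2S,4S)-7-(benzyloxy)-2-[4-(benzyloxy)phenyl]chromane-4,5-diyl diacetate | CC(=O)O[C@H]1C[C@@H](c2ccc(OCc3ccccc3)cc2)Oc2cc(OCc3ccccc3)cc(OC(C)=O)c12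
A1 | alternative 1 | 5,7-bis(benzyloxy)-2-[4-(benzyloxy)phenyl]-3-iodo-4H-chromen-4-one | O=c1c(I)c(-c2ccc(OCc3ccccc3)cc2)oc2cc(OCc3ccccc3)cc(OCc3ccccc3)c12
A2 | alternative 1 | {(2S)-5,7-bis(benzyloxy)-2-[4-(benzyloxy)phenyl]chroman-6-yl}boronic acid | OB(O)c1c(OCc2ccccc2)cc2c(c1OCc1ccccc1)CC[C@@H](c1ccc(OCc3ccccc3)cc1)O2
A3 | alternative 2 | 5,7-bis(benzyloxy)-2-[4-(benzyloxy)phenyl]chroman-4-one O-{(2S)-7-(benzyloxy)-2-[4-(benzyloxy)phenyl]chroman-5-yl}oxime | C1(=NOc2cc(OCc3ccccc3)cc3c2CC[C@@H](c2ccc(OCc4ccccc4)cc2)O3)CC(c2ccc(OCc3ccccc3)cc2)Oc2cc(OCc3ccccc3)cc(OCc3ccccc3)c12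
A4 | alternative 2 | benzofuran formed by closure of O5'' on C4 (benzofuro[3,2-c]chromene fused to the chroman, 6-aryl) | C1(c2ccc(OCc3ccccc3)cc2)Oc2cc(OCc3ccccc3)cc(OCc3ccccc3)c2-c2oc3c4CC[C@@H](c5ccc(OCc6ccccc6)cc5)Oc4cc(OCc4ccccc4)c3c21
A5 | alternative 3 | 5,7-bis(benzyloxy)-2-[4-(benzyloxy)phenyl]-3-[2,6-bis(benzyloxy)-4-hydroxy-3-(hydroxymethyl)phenyl]-4H-chromen-4-one | O=c1c(-c2c(OCc3ccccc3)cc(O)c(CO)c2OCc2ccccc2)c(-c2ccc(OCc3ccccc3)cc2)oc2cc(OCc3ccccc3)cc(OCc3ccccc3)c12
A6 | alternative 3 | 1-(benzyloxy)-4-ethenylbenzene | C=Cc1ccc(OCc2ccccc2)cc1
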